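**Retrosynthetic overview**
- The six-membered carbocycle is the benzene ring of a 2,5-dimethoxybenzoate: target ⇐ ethyl ester ⇐ triol on a norbornene template ⇐ p-quinone ⇐ arene.
- The tetrasubstituted ring alkene (heptenyl, CH2OH) is masked as the two quaternary ring-fusion carbons of a cyclopentadiene adduct and is released last by retro-Diels–Alder.
- Key step: enantioselective Diels–Alder of cyclopentadiene across the ester/alkenyl-bearing bond of the quinone, followed in the same flask by exo epoxidation, so the norbornene ring and the oxirane form in one operation.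
- On the template both ketones and the angular ester are reduced from the exo face, which puts both carbinols anti to the epoxide.
- Ring order: benzene ring (bought) → norbornene + oxirane (together) → norbornene opened thermally, leaving the epoxycyclohexene.

The hand of the ligand is selected to give the enantiomer of adduct 13 drawn below; the sense of induction is to be established on the first run.

**Step 1**
Reactants: 1 4-bromo-2,5-dimethoxybenzoic acid
Product: 2 methyl 4-bromo-2,5-dimethoxybenzoate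
Conditions: MeI, K2CO3, DMF, 25 °C
Reagents that add atoms: iodomethane, CI
Why: SN2 O-alkylation of the carboxylate (esterification) gives the ester that later directs metalation and activates the quinone; no stereocentre.

**Step 2**
Reactants: 2 methyl 4-bromo-2,5-dimethoxybenzoate
Product: 4 methyl 4-bromo-2-iodo-3,6-dimethoxybenzoate, via arylmagnesium chloride 3 (not isolated)
Conditions: TMPMgCl·LiCl (TMP = 2,2,6,6-tetramethylpiperidide), THF, −20 °C; then I2
Reagents that add atoms: iodine, II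
Why: Directed ortho-metalation with the Knochel–Hauser amide base removes the only hydrogen flanked by the ester and a methoxy group without Br/Mg exchange, and iodinolysis puts iodine on the carbon that will carry the heptenyl group; no stereocentre.

**Step 3**
Reactants: 4 methyl 4-bromo-2-iodo-3,6-dimethoxybenzoate; 5 hept-1-yne
Product: 7 methyl 4-bromo-2-[(1E)-hept-1-en-1-yl]-3,6-dimethoxybenzoate, via alkenylborane 6 (not isolated)
Conditions: 5, catecholborane, 70 °C; then 4, Pd(PPh3)4 (3 mol %), aq K2CO3, dioxane, 60 °C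
Reagents that add atoms: none
Why: syn-Hydroboration of the terminal alkyne fixes the E alkene, and the Suzuki–Miyaura coupling takes place at C–I in preference to C–Br (faster oxidative addition) with retention of alkene geometry.

**Step 4**
Reactants: 7 methyl 4-bromo-2-[(1E)-hept-1-en-1-yl]-3,6-dimethoxybenzoate; 8 ethyl (2E)-2-methylbut-2-enoate
Product: 10 methyl 4-[(2E)-4-ethoxy-3-methyl-4-oxobut-2-en-1-yl]-2-[(1E)-hept-1-en-1-yl]-3,6-dimethoxybenzoate, via silyl dienolate 9 (not isolated)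
Conditions: 8, LiN(i-Pr)2, DMPU, THF, −78 °C, then Me3SiCl; then 7, Pd(dba)2 (dba = dibenzylideneacetone, 2 mol %), P(t-Bu)3 (4 mol %), ZnF2, DMF, 80 °C
Reagents that add atoms: none
Why: Palladium-catalysed vinylogous (γ) arylation of the silyl dienolate, in which the methyl-blocked α-carbon forces C–C bond formation at the γ-terminus and conjugation returns the E enoate.

**Step 5**
Reactants: 10 methyl 4-[(2E)-4-ethoxy-3-methyl-4-oxobut-2-en-1-yl]-2-[(1E)-hept-1-en-1-yl]-3,6-dimethoxybenzoate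
Product: 11 methyl 4-[(2E)-4-ethoxy-3-methyl-4-oxobut-2-en-1-yl]-2-[(1E)-hept-1-en-1-yl]-3,6-dioxocyclohexa-1,4-diene-1-carboxylate
Conditions: (NH4)2Ce(NO3)6 (2.5 equiv), MeCN/H2O, 0 °C; used at once
Reagents that add atoms: water, O
Why: Oxidative demethylation of the p-dimethoxyarene (two one-electron oxidations with capture of water) gives the p-quinone; no stereocentre.

**Step 6 (key step)**
Reactants: 11 methyl 4-[(2E)-4-ethoxy-3-methyl-4-oxobut-2-en-1-yl]-2-[(1E)-hept-1-en-1-yl]-3,6-dioxocyclohexa-1,4-diene-1-carboxylate; 12 cyclopenta-1,3-diene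
Product: 14 methyl exo-4,5-epoxy-4-[(2E)-4-ethoxy-3-methyl-4-oxobut-2-en-1-yl]-2-[(1E)-hept-1-en-1-yl]-3,6-dioxo-endo-tricyclo[6.2.1.0(2,7)]undec-9-ene-7-carboxylate, via Diels–Alder adduct 13 (not isolated)
Conditions: 12 (5 equiv), Sm(OSO2CF3)3 (10 mol %), Ph-pybox (12 mol %, enantiomer giving the drawn adduct), 4 Å sieves, CH2Cl2, −78 to −40 °C; then acetone, 30% aq H2O2, Na2CO3, 0 °C
Reagents that add atoms: hydrogen peroxide, OO
Why: Proposed new method: two-point chelation of the ester carbonyl and the neighbouring ring carbonyl (C6=O) by the chiral samarium–pybox Lewis acid lowers the LUMO of the tetrasubstituted C1=C2 bond selectively, so cyclopentadiene adds there endo on the ligand-open face and creates both quaternary ring-fusion carbons (heptenyl and ester exo); the remaining C4=C5 ene-dione bond is then epoxidised by hydroperoxide from the convex exo face (Weitz–Scheffer), which fixes the two epoxide stereocentres relative to the template; the closest known chemistry is the lanthanide–pybox-catalysed Diels–Alder reaction of 2-alkoxycarbonyl-1,4-benzoquinones and the exo epoxidation of cyclopentadiene–quinone adducts, the new element being the tetrasubstituted, alkenyl-bearing dienophile.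

**Step 7**
Reactants: 14 methyl exo-4,5-epoxy-4-[(2E)-4-ethoxy-3-methyl-4-oxobut-2-en-1-yl]-2-[(1E)-hept-1-en-1-yl]-3,6-dioxo-endo-tricyclo[6.2.1.0(2,7)]undec-9-ene-7-carboxylate
Product: 15 ethyl (2E)-4-[exo-4,5-epoxy-2-[(1E)-hept-1-en-1-yl]-endo-3,endo-6-dihydroxy-7-(hydroxymethyl)-endo-tricyclo[6.2.1.0(2,7)]undec-9-en-4-yl]-2-methylbut-2-enoate
Conditions: LiBH4 (6 equiv), THF/MeOH, −20 to 20 °C
Reagents that add atoms: none
Why: Borohydride reduction in which hydride reaches both ketones only from the exo face (the endo face is blocked by the C9=C10 bridge), so both hydroxyls end anti to the exo epoxide, and the resulting alkoxyborohydrides reduce the neighbouring angular methyl ester (β-hydroxy-ester-assisted reduction) while the remote conjugated ethyl ester is spared.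

**Step 8**
Reactants: 15 ethyl (2E)-4-[exo-4,5-epoxy-2-[(1E)-hept-1-en-1-yl]-endo-3,endo-6-dihydroxy-7-(hydroxymethyl)-endo-tricyclo[6.2.1.0(2,7)]undec-9-en-4-yl]-2-methylbut-2-enoate
Product: 16 ethyl (2E)-4-[(1S,2R,5S,6R)-3-[(1E)-hept-1-en-1-yl]-2,5-dihydroxy-4-(hydroxymethyl)-7-oxabicyclo[4.1.0]hept-3-en-1-yl]-2-methylbut-2-enoate
Conditions: Ph2O, 200 °C, 20 min, argon sparge
Reagents that add atoms: none
Why: Thermal retro-Diels–Alder reaction, driven by relief of the two vicinal quaternary ring-fusion carbons and by formation of the conjugated diene, expels cyclopentadiene and unveils the tetrasubstituted alkene without touching the four stereocentres set on the template.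

**Step 9**
Reactants: 16 ethyl (2E)-4-[(1S,2R,5S,6R)-3-[(1E)-hept-1-en-1-yl]-2,5-dihydroxy-4-(hydroxymethyl)-7-oxabicyclo[4.1.0]hept-3-en-1-yl]-2-methylbut-2-enoate
Product: 17 (2E)-4-[(1S,2R,5S,6R)-3-[(1E)-hept-1-en-1-yl]-2,5-dihydroxy-4-(hydroxymethyl)-7-oxabicyclo[4.1.0]hept-3-en-1-yl]-2-methylbut-2-enoic acid
Conditions: LiOH, THF/H2O, 0 to 20 °C; then 1 M HCl to pH 4, 0 °C
Reagents that add atoms: lithium hydroxide, [Li+].[OH-]
Why: Saponification of the ethyl enoate (acyl–oxygen cleavage) under mild conditions leaves the epoxide and all stereocentres untouched.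

**Compound list**
1 | 4-bromo-2,5-dimethoxybenzoic acid | COc1cc(Br)c(OC)cc1C(=O)O | starting material
2 | methyl 4-bromo-2,5-dimethoxybenzoate | COc1cc(Br)c(OC)cc1C(=O)OC | intermediate
3 | [3-bromo-2,5-dimethoxy-6-(methoxycarbonyl)phenyl]magnesium chloride (LiCl complex, not isolated) | COC(=O)c1c(OC)cc(Br)c(OC)c1[Mg]Cl | intermediate
4 | methyl 4-bromo-2-iodo-3,6-dimethoxybenzoate | COc1cc(Br)c(OC)c(I)c1C(=O)OC | intermediate
5 | hept-1-yne | CCCCCC#C | starting material
6 | 2-[(1E)-hept-1-en-1-yl]-1,3,2-benzodioxaborole (not isolated) | CCCCC/C=C/B1Oc2ccccc2O1 | intermediate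
7 | methyl 4-bromo-2-[(1E)-hept-1-en-1-yl]-3,6-dimethoxybenzoate | CCCCC/C=C/c1c(OC)c(Br)cc(OC)c1C(=O)OC | intermediate
8 | ethyl (2E)-2-methylbut-2-enoate (ethyl tiglate) | C/C=C(\C)C(=O)OCC | starting material
9 | [(1-ethoxy-2-methylbuta-1,3-dien-1-yl)oxy]trimethylsilane (not isolated) | CCOC(O[Si](C)(C)C)=C(C)C=C | intermediate
10 | methyl 4-[(2E)-4-ethoxy-3-methyl-4-oxobut-2-en-1-yl]-2-[(1E)-hept-1-en-1-yl]-3,6-dimethoxybenzoate | CCCCC/C=C/c1c(OC)c(C/C=C(\C)C(=O)OCC)cc(OC)c1C(=O)OC | intermediate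
11 | methyl 4-[(2E)-4-ethoxy-3-methyl-4-oxobut-2-en-1-yl]-2-[(1E)-hept-1-en-1-yl]-3,6-dioxocyclohexa-1,4-diene-1-carboxylate | CCCCC/C=C/C1=C(C(=O)OC)C(=O)C=C(C/C=C(\C)C(=O)OCC)C1=O | intermediate
12 | cyclopenta-1,3-diene (cracked from the dimer) | C1C=CC=C1 | starting material
13 | endo Diels–Alder adduct, methyl 4-[(2E)-4-ethoxy-3-methyl-4-oxobut-2-en-1-yl]-2-[(1E)-hept-1-en-1-yl]-3,6-dioxotricyclo[6.2.1.0(2,7)]undeca-4,9-diene-7-carboxylate; C2-heptenyl and C7-ester cis and exo (syn to the C11 bridge); not isolated | CCCCC/C=C/[C@]12C(=O)C(C/C=C(\C)C(=O)OCC)=CC(=O)[C@@]1(C(=O)OC)[C@H]3C=C[C@@H]2C3 | intermediate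
14 | exo-4,5-epoxide of 13 (epoxide oxygen on the same face as the heptenyl and ester groups) | CCCCC/C=C/[C@]12C(=O)[C@]3(C/C=C(\C)C(=O)OCC)O[C@@H]3C(=O)[C@@]1(C(=O)OC)[C@H]4C=C[C@@H]2C4 | intermediate
15 | template-bound triol: exo epoxide, endo 3-OH and endo 6-OH (both anti to the epoxide), exo 7-CH2OH, side-chain ethyl ester intact | CCCCC/C=C/[C@]12[C@@H](O)[C@]3(C/C=C(\C)C(=O)OCC)O[C@@H]3[C@@H](O)[C@@]1(CO)[C@H]4C=C[C@@H]2C4 | intermediate
16 | ethyl (2E)-4-[(1S,2R,5S,6R)-3-[(1E)-hept-1-en-1-yl]-2,5-dihydroxy-4-(hydroxymethyl)-7-oxabicyclo[4.1.0]hept-3-en-1-yl]-2-methylbut-2-enoate | CCCCC/C=C/C1=C(CO)[C@H](O)[C@H]2O[C@@]2(C/C=C(\C)C(=O)OCC)[C@@H]1O | intermediate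
17 | (2E)-4-[(1S,2R,5S,6R)-3-[(1E)-hept-1-en-1-yl]-2,5-dihydroxy-4-(hydroxymethyl)-7-oxabicyclo[4.1.0]hept-3-en-1-yl]-2-methylbut-2-enoic acid | CCCCC/C=C/C1=C(CO)[C@H](O)[C@H]2O[C@@]2(C/C=C(\C)C(=O)O)[C@@H]1O | target

**Count**
Total steps: 9. Longest linear sequence: 9 (1 → 17). The route is a paper plan; the tags in the tricyclic SMILES were derived by hand from a three-dimensional model and were not checked with software.

**Three steps most likely to fail, with fallbacks**

Step 6. Cyclopentadiene may not add across the tetrasubstituted, alkenyl-bearing bond, or may add at C4=C5 instead. The fallback sets out from 4 and comes back at 16, and carries a linear hept-1-ynyl group (smaller and more electron-withdrawing) through the cycloaddition. Sonogashira coupling of 4 with 5 (Pd(PPh3)2Cl2, CuI, Et3N) gives methyl 4-bromo-2-(hept-1-yn-1-yl)-3,6-dimethoxybenzoate F1. The conditions of step 4 give methyl 4-[(2E)-4-ethoxy-3-methyl-4-oxobut-2-en-1-yl]-2-(hept-1-yn-1-yl)-3,6-dimethoxybenzoate F2, and those of step 5 give the alkynylquinone methyl 4-[(2E)-4-ethoxy-3-methyl-4-oxobut-2-en-1-yl]-2-(hept-1-yn-1-yl)-3,6-dioxocyclohexa-1,4-diene-1-carboxylate F3. The conditions of step 6 give the alkynyl Diels–Alder adduct F4 and from it the alkynyl exo-epoxide F5. LiBH4 as in step 7 gives the alkynyl template triol F6, and heating as in step 8 gives the enyne ester ethyl (2E)-4-[(1S,2R,5S,6R)-3-(hept-1-yn-1-yl)-2,5-dihydroxy-4-(hydroxymethyl)-7-oxabicyclo[4.1.0]hept-3-en-1-yl]-2-methylbut-2-enoate F7. Ruthenium-catalysed trans-hydrogenation ([Cp*RuCl(cod)], H2) then converts the alkyne into the E alkene, which is 16.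

Step 7. The borohydride may not distinguish the hindered angular ester from the side-chain ester. The fallback sets out from 14 and comes back at 17. Excess i-Bu2AlH (CH2Cl2, −78 to 0 °C) reduces both ketones (exo attack) and both esters to the template tetraol F8. While the ring fusion is sp3, its only allylic alcohol is the side-chain one, so MnO2 oxidises that position alone to the template enal F9. Pinnick oxidation (NaClO2, NaH2PO4, 2-methylbut-2-ene) gives the template carboxylic acid F10, and the cycloreversion of step 8 then delivers 17 directly, without the saponification.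

Step 8. The free epoxy-triol may not survive 200 °C, or the cycloreversion may be too slow without a carbonyl to drive it. The fallback sets out from 11 and comes back at 16, and uses 6,6-dimethylfulvene as the diene, whose adducts fragment near 120 °C. Under the conditions of step 6 it gives the fulvene Diels–Alder adduct F11 and from it the fulvene exo-epoxide F12. LiBH4 as in step 7 gives the fulvene template triol F13, and heating in toluene at about 120 °C releases dimethylfulvene and gives 16.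

**Further compounds**
F1 | step 6 | methyl 4-bromo-2-(hept-1-yn-1-yl)-3,6-dimethoxybenzoate | CCCCCC#Cc1c(OC)c(Br)cc(OC)c1C(=O)OC
F2 | step 6 | methyl 4-[(2E)-4-ethoxy-3-methyl-4-oxobut-2-en-1-yl]-2-(hept-1-yn-1-yl)-3,6-dimethoxybenzoate | CCCCCC#Cc1c(OC)c(C/C=C(\C)C(=O)OCC)cc(OC)c1C(=O)OC
F3 | step 6 | methyl 4-[(2E)-4-ethoxy-3-methyl-4-oxobut-2-en-1-yl]-2-(hept-1-yn-1-yl)-3,6-dioxocyclohexa-1,4-diene-1-carboxylate | CCCCCC#CC1=C(C(=O)OC)C(=O)C=C(C/C=C(\C)C(=O)OCC)C1=O
F4 | step 6 | alkynyl Diels–Alder adduct (endo; heptynyl and ester exo) | CCCCCC#C[C@]12C(=O)C(C/C=C(\C)C(=O)OCC)=CC(=O)[C@@]1(C(=O)OC)[C@H]3C=C[C@@H]2C3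
F5 | step 6 | alkynyl exo-epoxide | CCCCCC#C[C@]12C(=O)[C@]3(C/C=C(\C)C(=O)OCC)O[C@@H]3C(=O)[C@@]1(C(=O)OC)[C@H]4C=C[C@@H]2C4
F6 | step 6 | alkynyl template triol | CCCCCC#C[C@]12[C@@H](O)[C@]3(C/C=C(\C)C(=O)OCC)O[C@@H]3[C@@H](O)[C@@]1(CO)[C@H]4C=C[C@@H]2C4
F7 | step 6 | ethyl (2E)-4-[(1S,2R,5S,6R)-3-(hept-1-yn-1-yl)-2,5-dihydroxy-4-(hydroxymethyl)-7-oxabicyclo[4.1.0]hept-3-en-1-yl]-2-methylbut-2-enoate | CCCCCC#CC1=C(CO)[C@H](O)[C@H]2O[C@@]2(C/C=C(\C)C(=O)OCC)[C@@H]1O
F8 | step 7 | template tetraol (side chain reduced to the allylic alcohol) | CCCCC/C=C/[C@]12[C@@H](O)[C@]3(C/C=C(\C)CO)O[C@@H]3[C@@H](O)[C@@]1(CO)[C@H]4C=C[C@@H]2C4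
F9 | step 7 | template enal | CCCCC/C=C/[C@]12[C@@H](O)[C@]3(C/C=C(\C)C=O)O[C@@H]3[C@@H](O)[C@@]1(CO)[C@H]4C=C[C@@H]2C4
F10 | step 7 | template carboxylic acid | CCCCC/C=C/[C@]12[C@@H](O)[C@]3(C/C=C(\C)C(=O)O)O[C@@H]3[C@@H](O)[C@@]1(CO)[C@H]4C=C[C@@H]2C4
F11 | step 8 | fulvene Diels–Alder adduct (11-isopropylidene analogue of 13) | CCCCC/C=C/[C@]12C(=O)C(C/C=C(\C)C(=O)OCC)=CC(=O)[C@@]1(C(=O)OC)[C@H]3C=C[C@@H]2C3=C(C)C
F12 | step 8 | fulvene exo-epoxide (11-isopropylidene analogue of 14) | CCCCC/C=C/[C@]12C(=O)[C@]3(C/C=C(\C)C(=O)OCC)O[C@@H]3C(=O)[C@@]1(C(=O)OC)[C@H]4C=C[C@@H]2C4=C(C)C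
F13 | step 8 | fulvene template triol (11-isopropylidene analogue of 15) | CCCCC/C=C/[C@]12[C@@H](O)[C@]3(C/C=C(\C)C(=O)OCC)O[C@@H]3[C@@H](O)[C@@]1(CO)[C@H]4C=C[C@@H]2C4=C(C)C
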